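(The readings are calculated for an exercise; scatter was added.)

If starting material leaves the flask on a clock of its own, the quick number for summer and spring is a count of turnovers of that clock.

| setting | north | summer | spring |
|---|---|---|---|
| starting material | 0.050 M | 0.050 M | 0.050 M |
| partner | 0.20 M | 0.100 M | 0.100 M |
| protic impurity | 5 mM | 5.00 mM | 5.00 mM |
| remark | run made earlier |  |  |
| time |  | 3.0 min | 4.0 min |

north run (percent of the starting material charged)

| time / s | target / % | starting material / % | open intermediate / % |
|---|---|---|---|
| 10.0 | 5.3 | 86.1 | 5.3 |
| 15.0 | 11.2 | 80.4 | 4.3 |
| 25.0 | 21.6 | 70.2 | 2.4 |
| 40.0 | 34.3 | 56.7 | 1.2 |

(standard deviation of a reading: 0.3 percentage points)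



- which of these there is most of at the end, counted by the starting material in it, summer (starting material / open intermediate / target)
- which of these there is most of at the end, counted by the starting material in it, spring (starting material / open intermediate / target)
- final amount of the leader among these, as a percentage of the starting material charged, in summer
- final amount of the leader among these, as a percentage of the starting material charged, in spring

In the north run, the readings of starting material fall along one exponential. Its turnover time, in which the remaining fraction drops by a factor of e, reads 71.8 s between first and last reading. At the first reading, open intermediate stands level with target, and it then sinks to 1.2%. That reads as opening first and closure after.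

The reckoning here takes opening as the rate-limiting step, with a turnover time that stays put when partner drops from 4.00 to 2.00 equivalents. The north run holds a single partner charge, so this is a commitment.

Summer then gets 2.51 turnovers and spring 3.34, leaving 8.16% and 3.54% of starting material. Protic impurity is worth 10.0% of the charge, and the reckoning books that as lost, so it puts target at 81.8% in summer and 86.5% in spring.

The forecast also puts target first, but at 55% in summer and 64% in spring, “assuming first order in partner”. Its clock slows with less partner; the turnover count does not.

Target leads in both flasks, at 79.5% in summer and 85.1% in spring, with 10.6% and 5.06% of starting material left, against the 8.16% and 3.54% that the turnover count reckoned.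

starting material ⇌ open intermediate (K = 0.410, k = 0.0130 /s); partner → second intermediate (k = 0.0140 /s); open intermediate + second intermediate → target (k = 8.40 /M/s); starting material + protic impurity → quenched substrate (k = 0.930 /M/s) Spring's neighbour flask, with partner at 0.800 equiv, has the same 3.34 turnovers, which reckon 86.5% target. Its partner, the limiting reagent there, is worth 80.0% of the charge, less than that, so the reckoning stops at that figure. At 4.00 min that neighbour flask holds 71.9% target and 14.6% starting material, with 3.5% of its own partner charge free.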